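3 questions stand over this flask. Two ask for the amount of G per amount of X, and the third follows from that ratio, so the ratio is what I look for in the earlier runs.

in all of them: Z 0.50 M
- Monday's: E 0.26 M; run made earlier
- Thursday's: E 1.1 M; run made earlier
- flask: E 0.525 M; time 40 min

| run | time / min | G / % | X / % |
|---|---|---|---|
| Monday's | 3.00 | 11.1 | 17.3 |
| Monday's | 10.0 | 13.9 | 17.1 |
| Monday's | 15.0 | 9.1 | 18.9 |
| Monday's | 25.0 | 12.0 | 18.6 |
| Monday's | 40.0 | 10.8 | 18.4 |
| Monday's | 50.0 | 10.5 | 18.3 |
| Thursday's | 8.00 | 31.2 | 50.1 |
| Thursday's | 15.0 | 30.6 | 51.3 |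
| Thursday's | 25.0 | 30.3 | 47.5 |
| Thursday's | 30.0 | 29.5 | 51.4 |
| Thursday's | 40.0 | 31.0 | 50.6 |
| Thursday's | 50.0 | 29.6 | 50.2 |

(scatter of a reading: 1 percentage point)

* ratio of G to X at 8.0 s
* ratio of G to X at 40 min
* which of G and X there is more of at 40 min



I read the tables column against column before I reckon anything. In Monday's run, with cE at 0.26 M, the sum of the G column over the sum of the X column is 0.621. In Thursday's run, with cE at 1.1 M, X stands at 50.6% at 40.0 min against 18.4% on Monday, yet the same sum gives 0.605.

Row by row, Monday's ratios run from 0.481 to 0.813, so the gap between the two runs is far smaller than the spread of the rows. I therefore take the mean of the two, 0.613, and call it the split, the amount of G per amount of X, a selectivity factor.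

This flask has cE at 0.525 M, between the two runs, so I commit to the split at 40 min. It is less than one, so I expect more X than G. The time 8.0 s lies before the first row at 3.00 min, so there the split is an extrapolation that no reading backs.

The forecast gives 0.61 at 8.0 s, 0.61 at 40 min, and X ahead, with a wider range for the early time, since “a fast early ratio that later equilibrates can't be excluded”.

The flask gives 0.596 at 8.0 s, 0.595 at 40 min, and X ahead.

    Q ⇌ G (K = 2.20, k = 0.0248 /s)
    E → J (k = 0.0133 /s)
    Z + E → Q + D (k = 0.0591 /M/s)
    Q ⇌ X (K = 3.70, k = 0.0416 /s)

While E lasted, Z and E made Q and D, E also passed into J, and Q passed on to X and G: half of the turnover up to 40 min was done by 0.267 min for the first of these steps and by 0.506 min for Q into X. At 20.0 min, with E at 0% of its charge, this flask held Z 38.3%, Q 8.95%, X 33.1% and G 19.7%, and the same X and G stood at 400 min. The split on 33.1% of X gives 20.3% of G, and the flask holds 19.7%. The flask with 0.85 M of Z ends with X at 24.5%, on which the split gives 15.0% of G, and it holds 14.5%.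

The data come from a simulation from invented constants.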